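The runs stem from a simulated flask on assumed constants, and the scatter is random.

- At late times in both earlier runs the electrophile keeps falling while the target stays low: birch goes from 38% to 20% between 4.00 d and 8.00 d, with 5% target at the end.

| flask | electrophile | free base | protonated nucleophile | remark | time |
|---|---|---|---|---|---|
| birch | 0.050 M | 1.5 equiv (fed, over 30 h) | 0.53 equiv | run made earlier |  |
| ash | 0.050 M | 1.5 equiv (fed, over 30 h) | 0.79 equiv | run made earlier |  |
| flask | 0.050 M | 1.50 equiv (fed, over 30 h) | 1.05 equiv |  | 10 d |

| run | time / d | electrophile / % | target / % |
|---|---|---|---|
| birch | 0.625 | 92 | 3 |
| birch | 2.08 | 64 | 8 |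
| birch | 4.00 | 38 | 3 |
| birch | 6.00 | 25 | 3 |
| birch | 8.00 | 20 | 5 |
| ash | 0.625 | 94 | 3 |
| ash | 1.25 | 77 | 5 |
| ash | 2.50 | 45 | 7 |
| ash | 4.00 | 29 | 6 |
| ash | 8.00 | 11 | 6 |

(standard deviation of a reading: 2 percentage points)

- part of the electrophile that has reacted at 10 d
- share of the unused nucleophile that is free and not bound as protonated nucleophile, at 10 d

- the earlier runs do not show how much of nucleophile is bound; that part of a forecast is a guess

- Birch has lost 1.51 parts of electrophile per part of protonated nucleophile charged, so we read the target as taking a second electrophile.
- This gives our carried quantity, the reach 2.10: twice the protonated nucleophile charged, which on this reading is the electrophile that charge can consume; on the same reading, a reach below one equivalent makes nucleophile the limiting reagent.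
- Birch has a reach of 1.06, which barely covers its electrophile, and the flask has twice that.
- The reach gives a ceiling but no speed, so we replace each late curve by its mean first-order rate: 0.160 /d for birch and 0.242 /d for ash. Birch's rate is 0.661 of ash's and birch's charge of protonated nucleophile is 0.671 of ash's, so we scale the rate with the charge.
- The flask stands 0.260 above ash, as ash stands 0.260 above birch, so we apply the ash-to-birch ratio at 8.00 d once more and estimate 6.05% of the electrophile left in the flask at that time.
- The scaled rate 0.322 /d over the last 2.00 d leaves 3.18%, so our reckoning is 96.8% reacted; the readings do not show binding, so we commit to no free share.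
- We therefore charge the full 1.05 equiv and wait 10 d, since birch's late rate, with the smaller charge, is lower than ash's.
- The forecast gives 95% reacted and 40% free, in its words “No stall appears, so I assume an exchange constant near one with some binding”.
- The flask gives 97.8% reacted and 16.6% free.

    electrophile + nucleophile → acid set free + target (k = 1.70 /M/h)
    nucleophile + acid set free ⇌ protonated nucleophile, settled at all times (K = 24000 /M)
    acid set free + free base ⇌ salt of the base (K = 11000 /M, k = 66.0 /M/h)
    acid set free → by-product carried off (k = 0.0720 /h)
    electrophile + target → side product (k = 2.10 /M/h)

In the flask at 10.0 d, electrophile is used by the step with nucleophile at 0.92 of its rate in the step with target, and the flask then holds 7.64% target against 90.2% side product, each side product counting as two. The flask's reach of 2.10 stands against 97.8% reacted, while the neighbour flask with 0.260 equiv of protonated nucleophile has a reach of 0.520 and shows 51.4% reacted.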